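The cyclopentenone carries an α-ketol: the C1 ketone sits next to the fully substituted C5 carbinol of the five-membered ring (C2=C3, C4–OAc, side chain C1′ on C5). Everything rests on the C1–C5 disconnection, realised as a carbene-catalysed benzoin closure in which the C1 aldehyde, as acyl anion equivalent, adds to the C5 ketone; one operation makes the ring, the C1 carbonyl and the C5 stereocenter. The precursor is a 4,6-dioxygenated 5-oxoicosanal whose two oxygens (O4, O1′) are tied as an isopropylidene ketal, a cis-4,6-disubstituted 1,3-dioxan-5-one with a 3-oxopropyl arm, so that cis-fused closure puts the C5 hydroxyl trans to O4.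

Key step: step 9

Remark: locants follow the target ring (C1 ketone, C2=C3, C4–O, C5 carbinol, C1′ side-chain carbinol); in open-chain intermediates these carbons are C1–C5 and C6 of the icosane chain. The target is taken as (4R,5S,1′S), with O4 and C1′ cis on the ring.

Step 1
Reactants: 1 (4R)-4-benzyl-1,3-oxazolidin-2-one; 2 (benzyloxy)acetyl chloride
Product: 3 (4R)-4-benzyl-3-[(benzyloxy)acetyl]-1,3-oxazolidin-2-one
Conditions: n-BuLi, THF, −78 °C; then 2, −78 to 0 °C
Reagents that add atoms: none
Why: N-acylation of the lithiated oxazolidinone by the acid chloride (nucleophilic acyl substitution) attaches the glycolate unit to the auxiliary without touching its stereocenter.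

Step 2
Reactants: 3 (4R)-4-benzyl-3-[(benzyloxy)acetyl]-1,3-oxazolidin-2-one; 4 pentadecanal
Product: 5 (4R)-4-benzyl-3-[(2R,3S)-2-(benzyloxy)-3-hydroxyheptadecanoyl]-1,3-oxazolidin-2-one
Conditions: Bu2BOTf, Et3N, CH2Cl2, −78 to 0 °C; then 4, −78 to 0 °C; pH 7 buffer, MeOH, 30% H2O2, 0 °C
Reagents that add atoms: none
Why: Evans syn aldol reaction, in which the Z dibutylboron enolate of the glycolate imide reacts through a closed chair (Zimmerman–Traxler) transition state on the face away from the benzyl group of the auxiliary, setting C6 (the later C1′) as S and the temporary C5 center as R.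

Step 3
Reactants: 5 (4R)-4-benzyl-3-[(2R,3S)-2-(benzyloxy)-3-hydroxyheptadecanoyl]-1,3-oxazolidin-2-one
Product: 6 (2R,3S)-2-(benzyloxy)-3-hydroxy-N-methoxy-N-methylheptadecanamide
Conditions: MeNHOMe·HCl, AlMe3, CH2Cl2, −10 to 0 °C; aq. HCl work-up
Reagents that add atoms: N,O-dimethylhydroxylamine hydrochloride, CNOC.Cl
Why: Aluminium-amide transamidation (Weinreb amide formation), assisted by the free β-hydroxyl, displaces the oxazolidinone, which is recovered, and touches no stereocenter.

Step 4
Reactants: 6 (2R,3S)-2-(benzyloxy)-3-hydroxy-N-methoxy-N-methylheptadecanamide; 7 benzyl 3-bromopropyl ether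
Product: 9 (5R,6S)-1,5-bis(benzyloxy)-6-hydroxyicosan-4-one, via [3-(benzyloxy)propyl]magnesium bromide 8 (not isolated)
Conditions: 7, Mg, I2 (cat.), THF, 40 °C; then 6 (8 in excess, about 3.5 equiv), THF, −20 to 0 °C; aq. NH4Cl
Reagents that add atoms: none
Why: Weinreb ketone synthesis, in which one equivalent of the Grignard reagent deprotonates the hydroxyl and a second adds once to give a stable magnesium chelate that releases the ketone only on work-up, so over-addition is avoided.

Step 5
Reactants: 9 (5R,6S)-1,5-bis(benzyloxy)-6-hydroxyicosan-4-one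
Product: 10 (4R,5R,6S)-1,5-bis(benzyloxy)icosane-4,6-diol
Conditions: Et2BOMe, THF/MeOH (4:1), −78 °C; then NaBH4, −78 °C; MeOH co-evaporation
Reagents that add atoms: none
Why: Narasaka–Prasad reduction, in which the diethylboron chelate of the β-hydroxy ketone takes external hydride axially and anti to the α-benzyloxy group, setting C4 as R in the 1,3-syn relation to the C6 hydroxyl.

Step 6
Reactants: 10 (4R,5R,6S)-1,5-bis(benzyloxy)icosane-4,6-diol
Product: 11 (4R,5R,6S)-5-(benzyloxy)-4-[3-(benzyloxy)propyl]-2,2-dimethyl-6-tetradecyl-1,3-dioxane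
Conditions: 2,2-dimethoxypropane, PPTS (cat.), CH2Cl2, rt
Reagents that add atoms: 2,2-dimethoxypropane, COC(C)(C)OC
Why: Acid-catalysed transketalisation (acetonide formation) can engage only the two free hydroxyls, and the syn-1,3-diol gives the chair 1,3-dioxane with both carbon substituents equatorial, locking the O4/O6 pair for the key step.

Step 7
Reactants: 11 (4R,5R,6S)-5-(benzyloxy)-4-[3-(benzyloxy)propyl]-2,2-dimethyl-6-tetradecyl-1,3-dioxane
Product: 12 3-[(4R,5R,6S)-5-hydroxy-2,2-dimethyl-6-tetradecyl-1,3-dioxan-4-yl]propan-1-ol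
Conditions: H2 (1 atm), palladium on carbon (Pd/C, 10%), EtOAc, rt
Reagents that add atoms: none
Why: Catalytic hydrogenolysis of the benzyl ethers under neutral conditions frees the C1 and C5 hydroxyls and leaves the ketal and all stereocenters untouched.

Step 8
Reactants: 12 3-[(4R,5R,6S)-5-hydroxy-2,2-dimethyl-6-tetradecyl-1,3-dioxan-4-yl]propan-1-ol
Product: 13 3-[(4R,6S)-2,2-dimethyl-5-oxo-6-tetradecyl-1,3-dioxan-4-yl]propanal (the O4,O6-isopropylidene ketal of (4R,6S)-4,6-dihydroxy-5-oxoicosanal)
Conditions: (COCl)2, DMSO, CH2Cl2, −78 °C; then Et3N, −78 to −20 °C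
Reagents that add atoms: none
Why: Swern oxidation converts both hydroxyls into alkoxysulfonium salts before base is added, so the primary and the secondary alcohol are oxidised together without a hydroxy aldehyde that could close to a lactol; the temporary C5 center is erased and the diequatorial cis-4,6 arrangement, being the thermodynamic one, is not scrambled by the amine.

Step 9
Reactants: 13 3-[(4R,6S)-2,2-dimethyl-5-oxo-6-tetradecyl-1,3-dioxan-4-yl]propanal
Product: 14 (4S,4aS,7aR)-4a-hydroxy-2,2-dimethyl-4-tetradecylhexahydrocyclopenta[d][1,3]dioxin-5-one (the O3,O1′-isopropylidene ketal of (2S,3R)-2,3-dihydroxy-2-[(1S)-1-hydroxypentadecyl]cyclopentan-1-one)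
Conditions: 2-(pentafluorophenyl)-6,7-dihydro-5H-pyrrolo[2,1-c][1,2,4]triazol-2-ium tetrafluoroborate (20 mol %), Et3N (20 mol %), toluene (0.02 M), rt, argon
Reagents that add atoms: none
Why: The triazolylidene adds to the C1 aldehyde and proton transfer gives the enaminol (acyl anion equivalent), which attacks the C5 ketone; collapse of the adduct releases the carbene and the tertiary α-ketol. The closest known reaction type is the carbene-catalysed intramolecular crossed aldehyde–ketone benzoin of 2-(3-oxopropyl)cycloalkanones, which gives cis-fused bicyclic ketols. The cyclopentanone ring closes in the 5-exo-trig mode (C1 onto the C5 carbonyl). The new C5 stereocenter is controlled by the substrate: the 3-oxopropyl arm is equatorial on the chair dioxanone and closure to the cis-fused bicycle (new C1–C5 bond axial) is strongly preferred over the strained trans-fused alternative, so the hydroxyl becomes equatorial, trans to O4, with C1′ cis to O4; because both oxygens sit in the ring, the Felkin preference that an open-chain C1′ ether would exert against this face is removed. The step needs the aldehyde alone to act as acyl donor (only it can form the enaminol; no enal is present, so no homoenolate), suppression of aldol and intermolecular benzoin pathways (weak amine base, high dilution) and retention of the two α-stereocenters, which the thermodynamically preferred cis-4,6 arrangement secures.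

Step 10
Reactants: 14 (4S,4aS,7aR)-4a-hydroxy-2,2-dimethyl-4-tetradecylhexahydrocyclopenta[d][1,3]dioxin-5-one
Product: 16 (4S,4aS,7aR)-2,2-dimethyl-4-tetradecyl-4a-(trimethylsilyloxy)-4a,7a-dihydrocyclopenta[d][1,3]dioxin-5(4H)-one, via bis(trimethylsilyl) enol ether 15 (not isolated)
Conditions: Me3SiOTf, Et3N, CH2Cl2, 0 °C; volatiles removed, crude 15 taken up in MeCN; then Pd(OAc)2 (1.2 equiv), MeCN, rt
Reagents that add atoms: trimethylsilyl trifluoromethanesulfonate, C[Si](C)(C)OS(=O)(=O)C(F)(F)F
Why: Saegusa–Ito oxidation, in which soft enolisation can only go toward C2 because C5 is fully substituted (the tertiary hydroxyl is silylated in passing) and divalent palladium turns the silyl enol ether into the C2=C3 enone by β-hydride elimination.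

Step 11
Reactants: 16 (4S,4aS,7aR)-2,2-dimethyl-4-tetradecyl-4a-(trimethylsilyloxy)-4a,7a-dihydrocyclopenta[d][1,3]dioxin-5(4H)-one
Product: 17 (4R,5S)-4,5-dihydroxy-5-[(1S)-1-hydroxypentadecyl]cyclopent-2-en-1-one
Conditions: aq. HCl (1 M), THF, rt
Reagents that add atoms: none
Why: Acid-catalysed hydrolysis cleaves the trimethylsilyl ether and the isopropylidene ketal in one operation through the oxocarbenium ion at the ketal carbon, so no ring stereocenter is engaged.

Step 12
Reactants: 17 (4R,5S)-4,5-dihydroxy-5-[(1S)-1-hydroxypentadecyl]cyclopent-2-en-1-one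
Product: 18 (1R,5S)-5-[(1S)-1-(acetyloxy)pentadecyl]-5-hydroxy-4-oxocyclopent-2-en-1-yl acetate
Conditions: Ac2O, pyridine, CH2Cl2, 0 °C to rt
Reagents that add atoms: acetic anhydride, CC(=O)OC(C)=O
Why: Acetylation with Ac2O/pyridine esterifies the two secondary hydroxyls (C4 and C1′), while the hindered tertiary α-ketol hydroxyl at C5 should not react in the absence of a stronger acyl-transfer catalyst.

Compound list
1 | (4R)-4-benzyl-1,3-oxazolidin-2-one | O=C1OC[C@@H](Cc2ccccc2)N1 | starting material
2 | (benzyloxy)acetyl chloride | O=C(Cl)COCc1ccccc1 | starting material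
3 | (4R)-4-benzyl-3-[(benzyloxy)acetyl]-1,3-oxazolidin-2-one | O=C1OC[C@@H](Cc2ccccc2)N1C(=O)COCc1ccccc1 | intermediate
4 | pentadecanal | CCCCCCCCCCCCCCC=O | starting material
5 | (4R)-4-benzyl-3-[(2R,3S)-2-(benzyloxy)-3-hydroxyheptadecanoyl]-1,3-oxazolidin-2-one | CCCCCCCCCCCCCC[C@H](O)[C@@H](OCc1ccccc1)C(=O)N1[C@H](Cc2ccccc2)COC1=O | intermediate
6 | (2R,3S)-2-(benzyloxy)-3-hydroxy-N-methoxy-N-methylheptadecanamide | CCCCCCCCCCCCCC[C@H](O)[C@@H](OCc1ccccc1)C(=O)N(C)OC | intermediate
7 | benzyl 3-bromopropyl ether | BrCCCOCc1ccccc1 | starting material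
8 | [3-(benzyloxy)propyl]magnesium bromide | Br[Mg]CCCOCc1ccccc1 | intermediate
9 | (5R,6S)-1,5-bis(benzyloxy)-6-hydroxyicosan-4-one | CCCCCCCCCCCCCC[C@H](O)[C@@H](OCc1ccccc1)C(=O)CCCOCc1ccccc1 | intermediate
10 | (4R,5R,6S)-1,5-bis(benzyloxy)icosane-4,6-diol | CCCCCCCCCCCCCC[C@H](O)[C@@H](OCc1ccccc1)[C@H](O)CCCOCc1ccccc1 | intermediate
11 | (4R,5R,6S)-5-(benzyloxy)-4-[3-(benzyloxy)propyl]-2,2-dimethyl-6-tetradecyl-1,3-dioxane | CCCCCCCCCCCCCC[C@H](OC(C)(C)O1)[C@@H](OCc2ccccc2)[C@H]1CCCOCc1ccccc1 | intermediate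
12 | 3-[(4R,5R,6S)-5-hydroxy-2,2-dimethyl-6-tetradecyl-1,3-dioxan-4-yl]propan-1-ol | CCCCCCCCCCCCCC[C@H](OC(C)(C)O1)[C@@H](O)[C@H]1CCCO | intermediate
13 | 3-[(4R,6S)-2,2-dimethyl-5-oxo-6-tetradecyl-1,3-dioxan-4-yl]propanal | CCCCCCCCCCCCCC[C@H](OC(C)(C)O1)C(=O)[C@H]1CCC=O | intermediate
14 | (4S,4aS,7aR)-4a-hydroxy-2,2-dimethyl-4-tetradecylhexahydrocyclopenta[d][1,3]dioxin-5-one | CCCCCCCCCCCCCC[C@H](OC2(C)C)[C@@]1(O)C(=O)CC[C@H]1O2 | intermediate
15 | (4S,4aS,7aR)-2,2-dimethyl-4-tetradecyl-4a,5-bis(trimethylsilyloxy)-4,4a,7,7a-tetrahydrocyclopenta[d][1,3]dioxine | CCCCCCCCCCCCCC[C@H](OC2(C)C)[C@@]1(O[Si](C)(C)C)C(O[Si](C)(C)C)=CC[C@H]1O2 | intermediate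
16 | (4S,4aS,7aR)-2,2-dimethyl-4-tetradecyl-4a-(trimethylsilyloxy)-4a,7a-dihydrocyclopenta[d][1,3]dioxin-5(4H)-one | CCCCCCCCCCCCCC[C@H](OC2(C)C)[C@@]1(O[Si](C)(C)C)C(=O)C=C[C@H]1O2 | intermediate
17 | (4R,5S)-4,5-dihydroxy-5-[(1S)-1-hydroxypentadecyl]cyclopent-2-en-1-one | CCCCCCCCCCCCCC[C@H](O)[C@@]1(O)C(=O)C=C[C@H]1O | intermediate
18 | (1R,5S)-5-[(1S)-1-(acetyloxy)pentadecyl]-5-hydroxy-4-oxocyclopent-2-en-1-yl acetate | CCCCCCCCCCCCCC[C@H](OC(C)=O)[C@@]1(O)C(=O)C=C[C@H]1OC(C)=O | target

Total step count: 12. Longest linear sequence: 12 steps (from 1 and 2 to 18); the Grignard reagent 8 is made within step 4.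

Steps most likely to fail

Step 9. The hindered, doubly α-branched dioxanone carbonyl may be attacked too slowly, so that intermolecular aldol or benzoin oligomerisation of the aldehyde and base-induced epimerisation take over. The fallback sets out from 13 and forms the same C1–C5 bond reductively: SmI2 with t-BuOH in THF at −78 °C should effect a ketyl pinacol cyclisation (aldehyde ketyl onto the ketone) to the cis-fused cis-diol (4S,4aS,5R,7aR)-2,2-dimethyl-4-tetradecylhexahydrocyclopenta[d][1,3]dioxine-4a,5-diol F1. Oxidation of its secondary hydroxyl alone (SO3·pyridine, DMSO, i-Pr2NEt, Parikh–Doering conditions) then gives the α-ketol, and the route is rejoined at 14.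

Step 10. Silylation may be incomplete or may open the ketal under the silyl triflate, and the palladium-mediated dehydrosilylation may stall with reversion to the saturated ketone. The fallback sets out from 14 and uses selenoxide elimination: LiN(SiMe3)2 (2.2 equiv) in THF at −78 °C followed by PhSeBr should give (4S,4aS,7aR)-4a-hydroxy-2,2-dimethyl-6-(phenylselanyl)-4-tetradecylhexahydrocyclopenta[d][1,3]dioxin-5-one F2 as a mixture of C6 epimers. Oxidation with H2O2 and pyridine in CH2Cl2 at 0 °C and syn elimination of the selenoxide should give (4S,4aS,7aR)-4a-hydroxy-2,2-dimethyl-4-tetradecyl-4a,7a-dihydrocyclopenta[d][1,3]dioxin-5(4H)-one F3. F3 is hydrolysed under the conditions of step 11, and the route is rejoined at 17.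

Step 8. If one hydroxyl is oxidised ahead of the other, the transient hydroxy aldehyde can close to a six-membered lactol and be over-oxidised to the lactone; epimerisation next to the new ketone during the amine treatment is a lesser concern. The fallback sets out from 12 and oxidises the two positions one after the other. TBSCl and imidazole in CH2Cl2 at 0 °C should silylate the primary hydroxyl to give (4R,5R,6S)-4-[3-(tert-butyldimethylsilyloxy)propyl]-2,2-dimethyl-6-tetradecyl-1,3-dioxan-5-ol F4. Dess–Martin periodinane with NaHCO3 then gives (4R,6S)-4-[3-(tert-butyldimethylsilyloxy)propyl]-2,2-dimethyl-6-tetradecyl-1,3-dioxan-5-one F5. HF·pyridine in THF/pyridine frees (4R,6S)-4-(3-hydroxypropyl)-2,2-dimethyl-6-tetradecyl-1,3-dioxan-5-one F6, and a second Dess–Martin oxidation of the primary alcohol rejoins the route at 13.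

Further compounds
F1 | step 9 | (4S,4aS,5R,7aR)-2,2-dimethyl-4-tetradecylhexahydrocyclopenta[d][1,3]dioxine-4a,5-diol | CCCCCCCCCCCCCC[C@H](OC2(C)C)[C@@]1(O)[C@H](O)CC[C@H]1O2
F2 | step 10 | (4S,4aS,7aR)-4a-hydroxy-2,2-dimethyl-6-(phenylselanyl)-4-tetradecylhexahydrocyclopenta[d][1,3]dioxin-5-one (C6 epimers) | CCCCCCCCCCCCCC[C@H](OC2(C)C)[C@@]1(O)C(=O)C([Se]c3ccccc3)C[C@H]1O2
F3 | step 10 | (4S,4aS,7aR)-4a-hydroxy-2,2-dimethyl-4-tetradecyl-4a,7a-dihydrocyclopenta[d][1,3]dioxin-5(4H)-one | CCCCCCCCCCCCCC[C@H](OC2(C)C)[C@@]1(O)C(=O)C=C[C@H]1O2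
F4 | step 8 | (4R,5R,6S)-4-[3-(tert-butyldimethylsilyloxy)propyl]-2,2-dimethyl-6-tetradecyl-1,3-dioxan-5-ol | CCCCCCCCCCCCCC[C@H](OC(C)(C)O1)[C@@H](O)[C@H]1CCCO[Si](C)(C)C(C)(C)C
F5 | step 8 | (4R,6S)-4-[3-(tert-butyldimethylsilyloxy)propyl]-2,2-dimethyl-6-tetradecyl-1,3-dioxan-5-one | CCCCCCCCCCCCCC[C@H](OC(C)(C)O1)C(=O)[C@H]1CCCO[Si](C)(C)C(C)(C)C
F6 | step 8 | (4R,6S)-4-(3-hydroxypropyl)-2,2-dimethyl-6-tetradecyl-1,3-dioxan-5-one | CCCCCCCCCCCCCC[C@H](OC(C)(C)O1)C(=O)[C@H]1CCCO
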